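**Retrosynthetic overview**

1. Feature: in the tetrahydrofuran ring (O1, C2 with the aryl group, C3 with CH2OH, C4 with the aroyl group, C5 as CH2) the chain CH2OH–C3–C4–C5 is a 2,3-disubstituted butane-1,4-diol. It is the fully reduced form of an α,β-disubstituted γ-butyrolactone whose α-carbon (C3) carries the benzylic carbon C2 and whose β-carbon (C4) carries the ketone carbon.
2. Key disconnection: the C3–C2 and C4–C(=O) bonds go back to a one-flask conjugate addition–aldol of a lithiated 2-aryl-1,3-dithiane (masked aroyl anion) and a protected syringaldehyde on (5R)-5-menthyloxy-2(5H)-furanone; the acetal centre fixes C3 absolutely.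
3. Ring order: all benzene rings are bought. The tetrahydrofuran is the only ring made (step 8), by capture of the C2 benzylic cation by the C5 hydroxyl of the LiAlH4-derived triol (2,3-trans). Dithiane hydrolysis and base equilibration then turn the 3,4-cis ketone into the all-trans one.
4. Side chain: the erythro arylglycerol (Cα benzylic carbinol, Cβ aryloxy carbon, Cγ CH2OH) is cut at Cβ–O–aryl. A threo (αR,βR) 1,3-bis-silylated 1-arylglycerol from an Evans glycolate syn-aldol is joined to the freed ring phenol by Mitsunobu inversion; fluoride and hydrogenolysis then release the target.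

Key step: step 6

Assumption: the carbinol centre made in the aldol of step 6 is drawn as its S epimer; this centre is ionised in step 8, so either epimer serves.

**Route**

Step 1
Reactants: 1 syringaldehyde
Product: 2 4-(benzyloxy)-3,5-dimethoxybenzaldehyde
Conditions: BnBr, K2CO3, DMF, 60 °C
Reagents that add atoms: benzyl bromide, BrCc1ccccc1
Why: Williamson ether synthesis on the phenoxide of 1, the only acidic site, with a reactive benzylic bromide.

Step 2
Reactants: 2 4-(benzyloxy)-3,5-dimethoxybenzaldehyde; 3 propane-1,3-dithiol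
Product: 4 2-[4-(benzyloxy)-3,5-dimethoxyphenyl]-1,3-dithiane
Conditions: BF3·OEt2 (cat.), CH2Cl2, 0 °C → rt
Reagents that add atoms: none
Why: Lewis-acid-catalysed dithioacetalisation of the aromatic aldehyde installs the acyl-anion equivalent, and a catalytic amount of BF3·OEt2 at low temperature should leave the benzyl ether alone.

Step 3
Reactants: 1 syringaldehyde
Product: 5 4-(allyloxy)-3,5-dimethoxybenzaldehyde
Conditions: allyl bromide, K2CO3, DMF, 60 °C
Reagents that add atoms: allyl bromide, C=CCBr
Why: Williamson ether synthesis as in step 1, giving a phenol protecting group that can later be removed without touching the benzyl ether.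

Step 4
Reactants: 6 furfural
Product: 8 5-hydroxy-2(5H)-furanone (racemic), via furfural endoperoxide 7 (not isolated)
Conditions: O2, hν (visible), rose bengal (cat.), MeOH, rt
Reagents that add atoms: dioxygen, O=O
Why: Dye-sensitised singlet-oxygen [4+2] cycloaddition to the furan gives the endoperoxide, which loses the formyl carbon as methyl formate on methanolysis and leaves the hemiacetal butenolide.

Step 5
Reactants: 8 5-hydroxy-2(5H)-furanone; 9 (−)-menthol
Product: 10 (5R)-5-[(1R,2S,5R)-menthyloxy]-2(5H)-furanone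
Conditions: CSA (cat.), toluene, reflux, azeotropic removal of water; crystallisation from petroleum ether
Reagents that add atoms: none
Why: Acid-catalysed acetalisation of the cyclic hemiacetal with the chiral alcohol; the acetal carbon is configurationally mobile under the acid, so crystallisation should collect the material as the 5R diastereomer, which is the source of absolute configuration for the tetrahydrofuran part.

Step 6
Reactants: 4 2-[4-(benzyloxy)-3,5-dimethoxyphenyl]-1,3-dithiane; 10 (5R)-5-menthyloxy-2(5H)-furanone; 5 4-(allyloxy)-3,5-dimethoxybenzaldehyde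
Product: 13 (3S,4R,5R)-3-[(S)-(4-allyloxy-3,5-dimethoxyphenyl)(hydroxy)methyl]-4-[2-(4-benzyloxy-3,5-dimethoxyphenyl)-1,3-dithian-2-yl]-5-[(1R,2S,5R)-menthyloxy]dihydrofuran-2(3H)-one, via 2-lithio-2-aryl-1,3-dithiane 11 (not isolated), via lithium lactone enolate 12 (not isolated)
Conditions: n-BuLi, THF, −78 → −20 °C; then 10, −78 °C; then 5, −78 °C; aq. NH4Cl, −78 °C
Reagents that add atoms: none
Why: n-BuLi removes the C2 proton of dithiane 4 and the resulting soft, sulfur- and aryl-stabilised carbanion 11 adds in a Michael sense to C4 of butenolide 10, after which the lithium enolate 12 adds to aldehyde 5 in an aldol reaction, so that the C4–C(ketone) and C3–C2 bonds of the later tetrahydrofuran are formed in one flask. The closest known reaction type is the tandem conjugate addition–aldol trapping of lithiated 2-aryl-1,3-dithianes on 5-alkoxy-2(5H)-furanones used for lignan lactones. No ring is closed: the lactone of 10 is a temporary scaffold and is opened reductively in step 7. The centre at lactone C4 is controlled by the acetal centre C5 (attack anti to the menthyloxy group), the centre at C3 by the new C4 substituent (aldehyde approach anti to the dithianyl group, giving the 3,4-trans lactone), and the carbinol centre by the lithium aldol transition state, without consequence for the route. The step needs 1,4- rather than 1,2-addition, which the delocalised dithianyl anion and the low temperature should secure, and complete facial selectivity, which the single 5R acetal centre next to the alkene should secure. A cold quench keeps the aldol from reverting.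

Step 7
Reactants: 13 lactone adduct
Product: 14 (2R,3R)-2-[2-(4-benzyloxy-3,5-dimethoxyphenyl)-1,3-dithian-2-yl]-3-[(S)-(4-allyloxy-3,5-dimethoxyphenyl)(hydroxy)methyl]butane-1,4-diol
Conditions: LiAlH4, THF, 0 °C → rt; aq. NaOH work-up
Reagents that add atoms: none
Why: Hydride reduction of the lactone, followed by collapse of the ring-opened menthyl hemiacetal and reduction of the freed aldehyde, turns both carbonyl-level carbons into primary alcohols; the dithiane and the allyl and benzyl ethers are inert and C3 and C4 are not touched.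

Step 8
Reactants: 14 triol
Product: 15 [(2S,3R,4R)-2-(4-allyloxy-3,5-dimethoxyphenyl)-4-[2-(4-benzyloxy-3,5-dimethoxyphenyl)-1,3-dithian-2-yl]tetrahydrofuran-3-yl]methanol (2,3-trans, 3,4-cis)
Conditions: CSA (cat.), CH2Cl2, 0 °C → rt
Reagents that add atoms: none
Why: Acid ionises the electron-rich benzylic alcohol and the cation is captured by the primary hydroxyl on C5 in a 5-exo SN1 cycloetherification (the other primary hydroxyl could only close an oxetane); the reversible closure should settle on the ring with the C2 aryl group opposite the C3 hydroxymethyl and C4 dithianyl groups, which sets C2 as S.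

Step 9
Reactants: 15 tetrahydrofuran alcohol
Product: 16 (2S,3R,4R)-2-(4-allyloxy-3,5-dimethoxyphenyl)-4-[2-(4-benzyloxy-3,5-dimethoxyphenyl)-1,3-dithian-2-yl]-3-[(tert-butyldimethylsilyloxy)methyl]tetrahydrofuran
Conditions: TBSCl, imidazole, DMF, rt
Reagents that add atoms: tert-butyldimethylsilyl chloride, CC(C)(C)[Si](C)(C)Cl
Why: Standard silylation of the only hydroxyl group, which later keeps this oxygen from adding to the cis ketone as a bicyclic hemiketal and from competing in the Mitsunobu coupling.

Step 10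
Reactants: 16 silyl ether
Product: 17 (2S,3R,4R)-2-(4-allyloxy-3,5-dimethoxyphenyl)-4-(4-benzyloxy-3,5-dimethoxybenzoyl)-3-[(tert-butyldimethylsilyloxy)methyl]tetrahydrofuran (3,4-cis ketone)
Conditions: MeI, CaCO3, MeCN–H2O (9:1), 50 °C
Reagents that add atoms: water, O
Why: Alkylative dithiane hydrolysis, in which S-methylation turns the thioacetal into a leaving group and water delivers the aryl ketone under buffered, non-oxidising, mercury-free conditions that spare the allyl ether, the silyl ether and the electron-rich arenes.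

Step 11
Reactants: 17 3,4-cis ketone
Product: 18 (2S,3R,4S)-2-(4-allyloxy-3,5-dimethoxyphenyl)-4-(4-benzyloxy-3,5-dimethoxybenzoyl)-3-[(tert-butyldimethylsilyloxy)methyl]tetrahydrofuran (all-trans ketone)
Conditions: DBU (0.3 equiv), toluene, rt → 50 °C
Reagents that add atoms: none
Why: Base-mediated enolisation–reprotonation (α-epimerisation of a ketone) equilibrates C4, and the isomer with the aroyl group trans to the C3 silyloxymethyl group should dominate at equilibrium, which sets C4 as S; loss of the ring oxygen from the enolate would be a stereoelectronically poor 5-endo process and would in any case re-close without touching C2.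

Step 12
Reactants: 18 all-trans ketone
Product: 19 (2S,3R,4S)-4-(4-benzyloxy-3,5-dimethoxybenzoyl)-3-[(tert-butyldimethylsilyloxy)methyl]-2-(4-hydroxy-3,5-dimethoxyphenyl)tetrahydrofuran
Conditions: Pd(PPh3)4 (cat.), morpholine, THF, rt
Reagents that add atoms: none
Why: Zerovalent-palladium-catalysed allyl transfer from the aryl allyl ether to morpholine (Tsuji–Trost deallylation) frees one phenol and leaves the benzyl ether, the silyl ether and the ketone untouched.

Step 13
Reactants: 20 2-(allyloxy)acetic acid; 21 (S)-4-benzyloxazolidin-2-one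
Product: 23 (S)-3-[2-(allyloxy)acetyl]-4-benzyloxazolidin-2-one, via mixed pivalic anhydride 22 (not isolated)
Conditions: PivCl, Et3N, THF, −20 °C; then 21, LiCl, −20 °C → rt
Reagents that add atoms: none
Why: N-acylation of the oxazolidinone through the mixed anhydride, in which the hindered pivaloyl carbonyl directs attack to the glycolyl carbonyl.

Step 14
Reactants: 23 glycolyl imide; 24 4-(benzyloxy)-3-methoxybenzaldehyde
Product: 26 (4S)-3-[(2S,3R)-2-(allyloxy)-3-(4-benzyloxy-3-methoxyphenyl)-3-hydroxypropanoyl]-4-benzyloxazolidin-2-one, via dibutylboron Z-enolate 25 (not isolated)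
Conditions: Bu2BOTf, iPr2NEt, CH2Cl2, 0 °C; then 24, −78 → 0 °C; pH 7 buffer, MeOH, H2O2, 0 °C
Reagents that add atoms: none
Why: Evans syn-aldol, in which the boron Z-enolate reacts through a closed chair transition state on the enolate face away from the benzyl group of the (S)-auxiliary and so sets both new centres as 2S,3R, the threo arrangement of the two oxygens along the glycerol chain.

Step 15
Reactants: 26 aldol imide
Product: 27 (1R,2R)-2-(allyloxy)-1-(4-benzyloxy-3-methoxyphenyl)propane-1,3-diol
Conditions: LiBH4, MeOH (1 equiv), THF, 0 °C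
Reagents that add atoms: none
Why: Reductive cleavage of the imide by borohydride gives the primary alcohol and returns the auxiliary without touching either stereocentre.

Step 16
Reactants: 27 diol
Product: 28 (1R,2R)-2-(allyloxy)-1-(4-benzyloxy-3-methoxyphenyl)-1,3-bis(tert-butyldimethylsilyloxy)propane
Conditions: TBSOTf, 2,6-lutidine, CH2Cl2, 0 °C
Reagents that add atoms: tert-butyldimethylsilyl trifluoromethanesulfonate, CC(C)(C)[Si](C)(C)OS(=O)(=O)C(F)(F)F
Why: Silylation with a silyl triflate and a hindered base covers both the primary and the benzylic secondary hydroxyl.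

Step 17
Reactants: 28 bis-silyl ether
Product: 29 (1R,2R)-1-(4-benzyloxy-3-methoxyphenyl)-1,3-bis(tert-butyldimethylsilyloxy)propan-2-ol (threo)
Conditions: iBu2AlH, NiCl2(dppp) (cat.), toluene, 0 °C → rt; aq. potassium sodium tartrate
Reagents that add atoms: none
Why: Nickel-hydride-mediated cleavage of the alkyl allyl ether (hydrometalation of the alkene, then β-alkoxide elimination releasing propene) leaves benzyl and silyl ethers intact and exposes only the Cβ hydroxyl.

Step 18
Reactants: 19 ring phenol; 29 threo alcohol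
Product: 30 (2S,3R,4S)-4-(4-benzyloxy-3,5-dimethoxybenzoyl)-2-[4-{[(1R,2S)-1-(4-benzyloxy-3-methoxyphenyl)-1,3-bis(tert-butyldimethylsilyloxy)propan-2-yl]oxy}-3,5-dimethoxyphenyl]-3-[(tert-butyldimethylsilyloxy)methyl]tetrahydrofuran
Conditions: PPh3, DIAD, toluene, 0 °C → rt
Reagents that add atoms: none
Why: Mitsunobu etherification, in which the phenol (the only acidic partner) displaces the oxyphosphonium group of the single free secondary alcohol by SN2 with inversion and so converts the threo (αR,βR) alcohol into the erythro (αR,βS) aryl ether.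

Step 19
Reactants: 30 fully protected ether
Product: 31 (2S,3R,4S)-4-(4-benzyloxy-3,5-dimethoxybenzoyl)-2-[4-{[(1R,2S)-1-(4-benzyloxy-3-methoxyphenyl)-1,3-dihydroxypropan-2-yl]oxy}-3,5-dimethoxyphenyl]-3-(hydroxymethyl)tetrahydrofuran
Conditions: TBAF, AcOH, THF, rt → 40 °C
Reagents that add atoms: none
Why: Fluoride-mediated cleavage of the three silyl ethers, buffered with acetic acid so that the ketone α-centre and the benzylic positions are not exposed to strong base or acid.

Step 20
Reactants: 31 bis-benzyl ether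
Product: 32 CNP0236429.1, (2S,3R,4S)-2-[4-{[(1R,2S)-1,3-dihydroxy-1-(4-hydroxy-3-methoxyphenyl)propan-2-yl]oxy}-3,5-dimethoxyphenyl]-4-(4-hydroxy-3,5-dimethoxybenzoyl)-3-(hydroxymethyl)tetrahydrofuran
Conditions: H2 (1 atm), 10% Pd/C, EtOAc–MeOH, rt, stopped once both benzyl groups are gone
Reagents that add atoms: none
Why: Catalytic hydrogenolysis of the two aryl benzyl ethers, which under neutral conditions at atmospheric pressure should be cleaved well before the electron-rich aryl ketone, the benzylic alcohol or the benzylic ring C–O bond are attacked.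

**Compound list**

1 | syringaldehyde (4-hydroxy-3,5-dimethoxybenzaldehyde) | COc1cc(C=O)cc(OC)c1O | starting material
2 | 4-(benzyloxy)-3,5-dimethoxybenzaldehyde | COc1cc(C=O)cc(OC)c1OCc1ccccc1 | intermediate
3 | propane-1,3-dithiol | SCCCS | starting material
4 | 2-[4-(benzyloxy)-3,5-dimethoxyphenyl]-1,3-dithiane | COc1cc(C2SCCCS2)cc(OC)c1OCc1ccccc1 | intermediate
5 | 4-(allyloxy)-3,5-dimethoxybenzaldehyde | C=CCOc1c(OC)cc(C=O)cc1OC | intermediate
6 | furfural | O=Cc1ccco1 | starting material
7 | furfural endoperoxide (2,3,7-trioxabicyclo[2.2.1]hept-5-ene-1-carbaldehyde, racemic) | O=CC12OOC(C=C1)O2 | intermediate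
8 | 5-hydroxy-2(5H)-furanone (racemic) | O=C1C=CC(O)O1 | intermediate
9 | (−)-menthol, (1R,2S,5R)-2-isopropyl-5-methylcyclohexanol | C[C@@H]1CC[C@H]([C@@H](C1)O)C(C)C | starting material
10 | (5R)-5-[(1R,2S,5R)-menthyloxy]-2(5H)-furanone | O=C1C=C[C@H](O[C@@H]2C[C@H](C)CC[C@H]2C(C)C)O1 | intermediate
11 | 2-lithio-2-[4-(benzyloxy)-3,5-dimethoxyphenyl]-1,3-dithiane | [Li]C1(c2cc(OC)c(OCc3ccccc3)c(OC)c2)SCCCS1 | intermediate
12 | lithium (4R,5R)-4-[2-(4-benzyloxy-3,5-dimethoxyphenyl)-1,3-dithian-2-yl]-5-menthyloxy-4,5-dihydrofuran-2-olate (lactone enolate) | [Li]OC1=C[C@@H](C2(c3cc(OC)c(OCc4ccccc4)c(OC)c3)SCCCS2)[C@H](O[C@@H]2C[C@H](C)CC[C@H]2C(C)C)O1 | intermediate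
13 | (3S,4R,5R)-3-[(S)-(4-allyloxy-3,5-dimethoxyphenyl)(hydroxy)methyl]-4-[2-(4-benzyloxy-3,5-dimethoxyphenyl)-1,3-dithian-2-yl]-5-[(1R,2S,5R)-menthyloxy]dihydrofuran-2(3H)-one | O=C1O[C@@H](O[C@@H]2C[C@H](C)CC[C@H]2C(C)C)[C@H](C2(c3cc(OC)c(OCc4ccccc4)c(OC)c3)SCCCS2)[C@H]1[C@H](O)c1cc(OC)c(OCC=C)c(OC)c1 | intermediate
14 | (2R,3R)-2-[2-(4-benzyloxy-3,5-dimethoxyphenyl)-1,3-dithian-2-yl]-3-[(S)-(4-allyloxy-3,5-dimethoxyphenyl)(hydroxy)methyl]butane-1,4-diol | OC[C@H](C1(c2cc(OC)c(OCc3ccccc3)c(OC)c2)SCCCS1)[C@H](CO)[C@H](O)c1cc(OC)c(OCC=C)c(OC)c1 | intermediate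
15 | [(2S,3R,4R)-2-(4-allyloxy-3,5-dimethoxyphenyl)-4-[2-(4-benzyloxy-3,5-dimethoxyphenyl)-1,3-dithian-2-yl]tetrahydrofuran-3-yl]methanol | C=CCOc1c(OC)cc([C@H]2OC[C@H](C3(c4cc(OC)c(OCc5ccccc5)c(OC)c4)SCCCS3)[C@@H]2CO)cc1OC | intermediate
16 | (2S,3R,4R)-2-(4-allyloxy-3,5-dimethoxyphenyl)-4-[2-(4-benzyloxy-3,5-dimethoxyphenyl)-1,3-dithian-2-yl]-3-[(tert-butyldimethylsilyloxy)methyl]tetrahydrofuran | C=CCOc1c(OC)cc([C@H]2OC[C@H](C3(c4cc(OC)c(OCc5ccccc5)c(OC)c4)SCCCS3)[C@@H]2CO[Si](C)(C)C(C)(C)C)cc1OC | intermediate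
17 | (2S,3R,4R)-2-(4-allyloxy-3,5-dimethoxyphenyl)-4-(4-benzyloxy-3,5-dimethoxybenzoyl)-3-[(tert-butyldimethylsilyloxy)methyl]tetrahydrofuran (3,4-cis) | C=CCOc1c(OC)cc([C@H]2OC[C@H](C(=O)c3cc(OC)c(OCc4ccccc4)c(OC)c3)[C@@H]2CO[Si](C)(C)C(C)(C)C)cc1OC | intermediate
18 | (2S,3R,4S)-2-(4-allyloxy-3,5-dimethoxyphenyl)-4-(4-benzyloxy-3,5-dimethoxybenzoyl)-3-[(tert-butyldimethylsilyloxy)methyl]tetrahydrofuran (all-trans) | C=CCOc1c(OC)cc([C@H]2OC[C@@H](C(=O)c3cc(OC)c(OCc4ccccc4)c(OC)c3)[C@@H]2CO[Si](C)(C)C(C)(C)C)cc1OC | intermediate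
19 | (2S,3R,4S)-4-(4-benzyloxy-3,5-dimethoxybenzoyl)-3-[(tert-butyldimethylsilyloxy)methyl]-2-(4-hydroxy-3,5-dimethoxyphenyl)tetrahydrofuran | COc1cc([C@H]2OC[C@@H](C(=O)c3cc(OC)c(OCc4ccccc4)c(OC)c3)[C@@H]2CO[Si](C)(C)C(C)(C)C)cc(OC)c1O | intermediate
20 | 2-(allyloxy)acetic acid | C=CCOCC(=O)O | starting material
21 | (S)-4-benzyloxazolidin-2-one | O=C1N[C@@H](Cc2ccccc2)CO1 | starting material
22 | 2-(allyloxy)acetic pivalic anhydride | C=CCOCC(=O)OC(=O)C(C)(C)C | intermediate
23 | (S)-3-[2-(allyloxy)acetyl]-4-benzyloxazolidin-2-one | C=CCOCC(=O)N1C(=O)OC[C@@H]1Cc1ccccc1 | intermediate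
24 | 4-(benzyloxy)-3-methoxybenzaldehyde | COc1cc(C=O)ccc1OCc1ccccc1 | starting material
25 | dibutylboron Z-enolate of imide 23 | C=CCO/C=C(\OB(CCCC)CCCC)N1C(=O)OC[C@@H]1Cc1ccccc1 | intermediate
26 | (4S)-3-[(2S,3R)-2-(allyloxy)-3-(4-benzyloxy-3-methoxyphenyl)-3-hydroxypropanoyl]-4-benzyloxazolidin-2-one | C=CCO[C@H](C(=O)N1C(=O)OC[C@@H]1Cc1ccccc1)[C@H](O)c1ccc(OCc2ccccc2)c(OC)c1 | intermediate
27 | (1R,2R)-2-(allyloxy)-1-(4-benzyloxy-3-methoxyphenyl)propane-1,3-diol | C=CCO[C@H](CO)[C@H](O)c1ccc(OCc2ccccc2)c(OC)c1 | intermediate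
28 | (1R,2R)-2-(allyloxy)-1-(4-benzyloxy-3-methoxyphenyl)-1,3-bis(tert-butyldimethylsilyloxy)propane | C=CCO[C@H](CO[Si](C)(C)C(C)(C)C)[C@H](O[Si](C)(C)C(C)(C)C)c1ccc(OCc2ccccc2)c(OC)c1 | intermediate
29 | (1R,2R)-1-(4-benzyloxy-3-methoxyphenyl)-1,3-bis(tert-butyldimethylsilyloxy)propan-2-ol | O[C@H](CO[Si](C)(C)C(C)(C)C)[C@H](O[Si](C)(C)C(C)(C)C)c1ccc(OCc2ccccc2)c(OC)c1 | intermediate
30 | tris-silyl, bis-benzyl protected target (ring 2S,3R,4S; side chain αR,βS) | COc1cc([C@@H](O[Si](C)(C)C(C)(C)C)[C@H](CO[Si](C)(C)C(C)(C)C)Oc2c(OC)cc([C@H]3OC[C@@H](C(=O)c4cc(OC)c(OCc5ccccc5)c(OC)c4)[C@@H]3CO[Si](C)(C)C(C)(C)C)cc2OC)ccc1OCc1ccccc1 | intermediate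
31 | bis-benzyl ether of the target (ring 2S,3R,4S; side chain αR,βS) | COc1cc([C@@H](O)[C@H](CO)Oc2c(OC)cc([C@H]3OC[C@@H](C(=O)c4cc(OC)c(OCc5ccccc5)c(OC)c4)[C@@H]3CO)cc2OC)ccc1OCc1ccccc1 | intermediate
32 | CNP0236429.1 | COc1cc([C@@H](O)[C@H](CO)Oc2c(OC)cc([C@H]3OC[C@@H](C(=O)c4cc(OC)c(O)c(OC)c4)[C@@H]3CO)cc2OC)ccc1O | target

**Step count**

Total: 20 steps. Longest linear sequence: 12 steps (steps 1, 2 or steps 4, 5, then steps 6–12 and 18–20); the side-chain branch is 5 steps (13–17) before the coupling.

**Steps most likely to fail**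

Step 18 (Mitsunobu coupling). The displacement has to occur at a secondary carbon flanked by two silyloxy-bearing carbons and uses a phenol with two ortho methoxy groups. It may therefore be slow, and elimination, silyl migration or participation of the neighbouring electron-rich arene may erode yield or inversion. Fallback, setting out from 29 and 19 and coming back at 30: the activation is separated from the substitution. The alcohol is converted into (1R,2R)-1-(4-benzyloxy-3-methoxyphenyl)-1,3-bis(tert-butyldimethylsilyloxy)propan-2-yl trifluoromethanesulfonate F1 (Tf2O, 2,6-lutidine, CH2Cl2, −78 °C). F1 is then displaced by the preformed caesium phenoxide of 19 (Cs2CO3, DMF, −20 °C → rt) in a Williamson-type SN2 reaction with inversion, which gives 30 directly.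

Step 8 (cycloetherification). The benzylic cation may instead be captured by the nearby dithiane-bearing arene (Friedel–Crafts closure of a six-membered carbocycle), or the ring may close with incomplete 2,3-trans selectivity. Fallback, setting out from 14 and coming back at 15: the allyl group is removed first (Pd(PPh3)4, morpholine, THF) to give the phenolic triol F2. With the free para-hydroxyl the benzylic position ionises through a para-quinone methide under much milder acid (PPTS, CH2Cl2, rt), and reversible oxa-Michael addition of the C5 hydroxyl should give the phenolic tetrahydrofuran F3 without arene attack. Selective O-allylation of the phenol (allyl bromide, K2CO3, acetone) returns to 15.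

Step 6 (key step). The hindered lactone enolate may be captured incompletely, the aldol may revert on warming, or regiocontrol may be lost in the first addition (1,2- instead of 1,4-attack). Fallback, setting out from 4 and 10 and coming back at 13: the two bond formations are run separately. The conjugate addition is quenched at −78 °C with NH4Cl to isolate the trans lactone F4. Enolate 12 is then regenerated from F4 with LDA (THF, −78 °C) and treated with aldehyde 5 under independently chosen conditions (excess aldehyde, cold acidic quench), which gives 13.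

Further compounds
F1 | step 18 | (1R,2R)-1-(4-benzyloxy-3-methoxyphenyl)-1,3-bis(tert-butyldimethylsilyloxy)propan-2-yl trifluoromethanesulfonate | O=S(=O)(O[C@H](CO[Si](C)(C)C(C)(C)C)[C@H](O[Si](C)(C)C(C)(C)C)c1ccc(OCc2ccccc2)c(OC)c1)C(F)(F)F
F2 | step 8 | (2R,3R)-2-[2-(4-benzyloxy-3,5-dimethoxyphenyl)-1,3-dithian-2-yl]-3-[(S)-hydroxy(4-hydroxy-3,5-dimethoxyphenyl)methyl]butane-1,4-diol | OC[C@H](C1(c2cc(OC)c(OCc3ccccc3)c(OC)c2)SCCCS1)[C@H](CO)[C@H](O)c1cc(OC)c(O)c(OC)c1
F3 | step 8 | 4-[(2S,3R,4R)-4-[2-(4-benzyloxy-3,5-dimethoxyphenyl)-1,3-dithian-2-yl]-3-(hydroxymethyl)tetrahydrofuran-2-yl]-2,6-dimethoxyphenol | COc1cc([C@H]2OC[C@H](C3(c4cc(OC)c(OCc5ccccc5)c(OC)c4)SCCCS3)[C@@H]2CO)cc(OC)c1O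
F4 | step 6 | (4R,5R)-4-[2-(4-benzyloxy-3,5-dimethoxyphenyl)-1,3-dithian-2-yl]-5-[(1R,2S,5R)-menthyloxy]dihydrofuran-2(3H)-one | O=C1C[C@@H](C2(c3cc(OC)c(OCc4ccccc4)c(OC)c3)SCCCS2)[C@H](O[C@@H]2C[C@H](C)CC[C@H]2C(C)C)O1
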